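**Retrosynthetic overview**

- Ring C (the flavan pyran) is closed last, at O1–C2, by Mitsunobu inversion of an (R)-1,3-diarylpropan-1-ol. That alcohol comes from Claisen–Schmidt union of a ring B/D methyl ketone with a ring A salicylaldehyde, conjugate reduction and CBS reduction.
- Ring D (the 3-hydroxy-2,2-dimethyl-dihydropyran on ring B) is made first and is disconnected at C3–C2. The chroman-3-one comes from an arylacetaldehyde (its acyl carbon is C3) and a tertiary α-aryloxy radical (C2), released by decarboxylation of an aryloxyisobutyric acid active ester.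
- Enabling feature: C2 of ring D is a fully substituted carbon carrying the ring B ether oxygen O1 and two methyls, so it is the radical of an aryloxyisobutyric acid. C3 is an oxygenated carbon next to benzylic C4, so it is the carbonyl of an arylacetaldehyde. Both arms sit ortho on ring B, which makes the closure six-membered.
- Both arms derive from one phenol: regioselective 4-O-allylation, Claisen shift, Bargellini reaction on the freed phenol, ozonolysis. The ring B prenyl comes from Negishi coupling at C–Br, the ring A 1,1-dimethylallyl group from γ-selective Suzuki–Miyaura coupling.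
- Stereocentres: C3 of ring D by reagent-controlled CBS reduction of the ketone from the key step; flavan C2 by CBS reduction then inversion. Ring order: D, then C (rings A and B are bought arenes).

Key step: step 8

Remark: the SMILES is read as 2S at the flavan carbon and 3S at the carbinol carbon of ring D. Ring A is the benzo ring of the flavan, ring C its pyran ring, ring B the 2-aryl ring, ring D the dimethyl-dihydropyran fused to ring B (O1, C2, C3, C4 in chroman numbering).

**Step 1**
Reactants: 1 2-bromo-4,5-dimethoxybenzonitrile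
Product: 2 2-bromo-4,5-dihydroxybenzonitrile
Conditions: BBr3 (3 equiv), CH2Cl2, −78 °C → rt; MeOH, then H2O
Reagents that add atoms: none
Why: Lewis acid-mediated cleavage of both aryl methyl ethers by bromide attack on the O-methyl groups; the nitrile and the aryl bromide are inert.

**Step 2**
Reactants: 2 2-bromo-4,5-dihydroxybenzonitrile
Product: 3 4-(allyloxy)-2-bromo-5-hydroxybenzonitrile
Conditions: allyl bromide (1.05 equiv), K2CO3 (1.0 equiv), DMF, 0 °C → rt
Reagents that add atoms: allyl bromide, C=CCBr
Why: Williamson etherification in which the phenol para to the nitrile is the more acidic one and is therefore the one alkylated by one equivalent of base, as is known for 3,4-dihydroxyaryl carbonyl compounds.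

**Step 3**
Reactants: 3 4-(allyloxy)-2-bromo-5-hydroxybenzonitrile
Product: 4 4-(allyloxy)-2-bromo-5-(methoxymethoxy)benzonitrile
Conditions: MOMCl, iPr2NEt, CH2Cl2, 0 °C → rt
Reagents that add atoms: chloromethyl methyl ether, COCCl
Why: Base-mediated acetalisation of the remaining phenol gives a MOM ether that survives the Claisen temperature, base and organometallic reagents and cannot migrate to the neighbouring oxygen.

**Step 4**
Reactants: 4 4-(allyloxy)-2-bromo-5-(methoxymethoxy)benzonitrile
Product: 6 3-allyl-2-bromo-4-hydroxy-5-(methoxymethoxy)benzonitrile, via ortho-dienone 5 (not isolated)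
Conditions: N,N-diethylaniline, 190 °C, sealed tube
Reagents that add atoms: none
Why: Aromatic Claisen rearrangement ([3,3] shift then tautomerisation); of the two ortho positions only the one between the oxygen and C–Br carries hydrogen, so dienone 5 can re-aromatise only to 6.

**Step 5**
Reactants: 6 3-allyl-2-bromo-4-hydroxy-5-(methoxymethoxy)benzonitrile
Product: 8 2-[2-allyl-3-bromo-4-cyano-6-(methoxymethoxy)phenoxy]-2-methylpropanoic acid, via acid chloride 7 (not isolated)
Conditions: acetone (solvent), CHCl3 (3 equiv), powdered NaOH (6 equiv), 0 °C → rt; cold aq. citric acid to pH 3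
Reagents that add atoms: acetone, CC(C)=O; chloroform, ClC(Cl)Cl; sodium hydroxide, [Na+].[OH-]
Why: Bargellini reaction, in which trichloromethide adds to acetone, the derived gem-dichloroepoxide is opened at its tertiary carbon by the hindered phenoxide and acid chloride 7 is hydrolysed; this sequence tolerates ortho,ortho'-disubstituted phenols where direct alkylation with a tertiary bromide is slow.

**Step 6**
Reactants: 8 2-[2-allyl-3-bromo-4-cyano-6-(methoxymethoxy)phenoxy]-2-methylpropanoic acid
Product: 9 1,3-dioxoisoindolin-2-yl 2-[2-allyl-3-bromo-4-cyano-6-(methoxymethoxy)phenoxy]-2-methylpropanoate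
Conditions: N-hydroxyphthalimide, N,N'-diisopropylcarbodiimide, DMAP (cat.), CH2Cl2, rt
Reagents that add atoms: N-hydroxyphthalimide, O=C1c2ccccc2C(=O)N1O
Why: Carbodiimide esterification of the tertiary acid installs the redox-active ester that later serves as a traceless source of the tertiary radical.

**Step 7**
Reactants: 9 1,3-dioxoisoindolin-2-yl 2-[2-allyl-3-bromo-4-cyano-6-(methoxymethoxy)phenoxy]-2-methylpropanoate
Product: 11 1,3-dioxoisoindolin-2-yl 2-[3-bromo-4-cyano-6-(methoxymethoxy)-2-(2-oxoethyl)phenoxy]-2-methylpropanoate, via secondary ozonide 10 (not isolated)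
Conditions: O3, CH2Cl2, −78 °C; then Me2S, −78 °C → rt; used at once
Reagents that add atoms: ozone, [O-][O+]=O
Why: Ozonolysis with reductive work-up cleaves the only alkene to the arylacetaldehyde; the arene is deactivated by nitrile and bromide and the active ester is inert to ozone.

**Step 8**
Reactants: 11 1,3-dioxoisoindolin-2-yl 2-[3-bromo-4-cyano-6-(methoxymethoxy)-2-(2-oxoethyl)phenoxy]-2-methylpropanoate
Product: 12 5-bromo-8-(methoxymethoxy)-2,2-dimethyl-3-oxochromane-6-carbonitrile
Conditions: 3-(2,6-diisopropylphenyl)-5,6,7,8-tetrahydro-4H-cyclohepta[d]thiazol-3-ium perchlorate (15 mol %), Cs2CO3 (20 mol %), DMSO (0.02 M), 60 °C, N2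
Reagents that add atoms: none
Why: Proposed new method: the thiazolylidene adds to the aldehyde to give the Breslow intermediate, whose enolate transfers one electron to the tethered N-acyloxyphthalimide; loss of phthalimide anion and CO2 leaves the tertiary α-aryloxy radical (future C2 with both methyls) and the persistent azolium-stabilised ketyl radical (future C3) in the same molecule, and their recombination followed by release of the carbene gives the ketone, the closest known reaction type being the intermolecular carbene-catalysed decarboxylative radical acylation of aliphatic aldehydes with tertiary N-acyloxyphthalimides. Ring D closes by six-membered recombination of this 1,6-diradical, whose termini are held ortho on ring B and folded together by the gem-dimethyl group. No stereocentre is formed, since C2 carries two methyls and C3 emerges as the carbonyl that step 9 reduces under reagent control. The step needs intramolecular electron transfer and coupling to outrun aldol self-condensation of the arylacetaldehyde and intermolecular coupling, which the ortho tether, the catalytic amount of base and high dilution should secure. The aryl bromide, nitrile and MOM ether are inert to these metal-free conditions, and the carboxyl group that activated C2 leaves as CO2.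

**Step 9**
Reactants: 12 5-bromo-8-(methoxymethoxy)-2,2-dimethyl-3-oxochromane-6-carbonitrile
Product: 13 (S)-5-bromo-3-hydroxy-8-(methoxymethoxy)-2,2-dimethylchromane-6-carbonitrile
Conditions: (R)-2-methyl-CBS-oxazaborolidine [(R)-1-methyl-3,3-diphenyltetrahydro-1H,3H-pyrrolo[1,2-c][1,3,2]oxazaborole] (0.2 equiv), BH3·SMe2 (0.7 equiv), THF, −20 °C; MeOH quench
Reagents that add atoms: none
Why: Corey–Bakshi–Shibata reduction, in which the ketone binds the catalyst boron anti to the quaternary C2 (large group) and hydride is delivered to the face that gives the 3S carbinol, so the stereocentre is set by the reagent alone.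

**Step 10**
Reactants: 13 (S)-5-bromo-3-hydroxy-8-(methoxymethoxy)-2,2-dimethylchromane-6-carbonitrile
Product: 14 (S)-5-bromo-8-(methoxymethoxy)-2,2-dimethyl-3-(triethylsilyloxy)chromane-6-carbonitrile
Conditions: TESOTf, 2,6-lutidine, CH2Cl2, −78 → 0 °C
Reagents that add atoms: triethylsilyl trifluoromethanesulfonate, CC[Si](CC)(CC)OS(=O)(=O)C(F)(F)F
Why: Silylation of the hindered secondary alcohol with the silyl triflate protects it from the organometallic steps and the Mitsunobu closure, and the TES ether is removed later together with the MOM ethers.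

**Step 11**
Reactants: 14 (S)-5-bromo-8-(methoxymethoxy)-2,2-dimethyl-3-(triethylsilyloxy)chromane-6-carbonitrile
Product: 15 (S)-8-(methoxymethoxy)-2,2-dimethyl-5-(3-methylbut-2-en-1-yl)-3-(triethylsilyloxy)chromane-6-carbonitrile
Conditions: (3-methylbut-2-en-1-yl)zinc bromide (1.5 equiv), Pd(OAc)2 (2 mol %), 2-dicyclohexylphosphino-2',6'-bis(dimethylamino)biphenyl (CPhos, 4 mol %), THF, rt
Reagents that add atoms: (3-methylbut-2-en-1-yl)zinc bromide, CC(C)=CC[Zn]Br
Why: Negishi coupling of the ortho,ortho'-disubstituted aryl bromide (activated by the ortho nitrile), in which the bulky biarylphosphine favours reductive elimination from the primary σ-allyl palladium and hence the linear prenyl isomer.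

**Step 12**
Reactants: 15 (S)-8-(methoxymethoxy)-2,2-dimethyl-5-(3-methylbut-2-en-1-yl)-3-(triethylsilyloxy)chromane-6-carbonitrile
Product: 17 1-[(S)-8-(methoxymethoxy)-2,2-dimethyl-5-(3-methylbut-2-en-1-yl)-3-(triethylsilyloxy)chroman-6-yl]ethan-1-one, via N-magnesio ketimine 16 (not isolated)
Conditions: MeMgBr (3 equiv), THF–toluene, 70 °C; then 1 M aq. HCl, 0 °C, 10 min
Reagents that add atoms: methylmagnesium bromide, C[Mg]Br; water, O
Why: Grignard addition to the nitrile stops at ketimine salt 16, which brief cold aqueous acid hydrolyses to the methyl ketone without cleaving the TES or MOM ethers.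

**Step 13**
Reactants: 18 5-bromo-2,4-dihydroxybenzaldehyde
Product: 19 5-bromo-2-hydroxy-4-(methoxymethoxy)benzaldehyde
Conditions: MOMCl (1.05 equiv), iPr2NEt, CH2Cl2, 0 °C
Reagents that add atoms: chloromethyl methyl ether, COCCl
Why: Selective alkylation of the 4-hydroxyl, the more acidic and unchelated phenol, while the 2-hydroxyl stays hydrogen-bonded to the aldehyde.

**Step 14**
Reactants: 19 5-bromo-2-hydroxy-4-(methoxymethoxy)benzaldehyde
Product: 20 2-hydroxy-4-(methoxymethoxy)-5-(2-methylbut-3-en-2-yl)benzaldehyde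
Conditions: prenyl pinacol boronate (1.5 equiv), Pd(OAc)2 (3 mol %), 1,1'-bis(di-tert-butylphosphino)ferrocene (3.5 mol %), K2CO3, THF–H2O, 65 °C
Reagents that add atoms: 4,4,5,5-tetramethyl-2-(3-methylbut-2-en-1-yl)-1,3,2-dioxaborolane, CC(C)=CCB1OC(C)(C)C(C)(C)O1
Why: γ-Selective Suzuki–Miyaura allylation, in which transmetalation with allyl transposition gives the tertiary σ-allyl palladium and the bulky electron-rich bisphosphine makes reductive elimination faster than isomerisation, giving the 1,1-dimethylallyl arene.

**Step 15**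
Reactants: 17 1-[(S)-8-(methoxymethoxy)-2,2-dimethyl-5-(3-methylbut-2-en-1-yl)-3-(triethylsilyloxy)chroman-6-yl]ethan-1-one; 20 2-hydroxy-4-(methoxymethoxy)-5-(2-methylbut-3-en-2-yl)benzaldehyde
Product: 22 (E)-3-[2-hydroxy-4-(methoxymethoxy)-5-(2-methylbut-3-en-2-yl)phenyl]-1-[(S)-8-(methoxymethoxy)-2,2-dimethyl-5-(3-methylbut-2-en-1-yl)-3-(triethylsilyloxy)chroman-6-yl]prop-2-en-1-one, via aldol adduct 21 (not isolated)
Conditions: KOH (aq. 50 %), EtOH, rt → 40 °C; AcOH work-up
Reagents that add atoms: none
Why: Claisen–Schmidt condensation in which 17 is the only enolisable ketone and 20 the only aldehyde, and dehydration of aldol 21 gives the conjugated E-enone.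

**Step 16**
Reactants: 22 the E-enone of step 15
Product: 23 3-[2-hydroxy-4-(methoxymethoxy)-5-(2-methylbut-3-en-2-yl)phenyl]-1-[(S)-8-(methoxymethoxy)-2,2-dimethyl-5-(3-methylbut-2-en-1-yl)-3-(triethylsilyloxy)chroman-6-yl]propan-1-one
Conditions: Cu(OAc)2·H2O (5 mol %), 1,2-bis(diphenylphosphino)benzene (5 mol %), (EtO)2MeSiH (3 equiv), t-BuOH (3 equiv), toluene, rt; aq. NH4F work-up
Reagents that add atoms: none
Why: Copper hydride conjugate reduction adds hydride only to the enone β-carbon and the copper enolate is protonated by tert-butanol, leaving the prenyl and vinyl groups and the ketone untouched.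

**Step 17**
Reactants: 23 the saturated ketone of step 16
Product: 24 (R)-3-[2-hydroxy-4-(methoxymethoxy)-5-(2-methylbut-3-en-2-yl)phenyl]-1-[(S)-8-(methoxymethoxy)-2,2-dimethyl-5-(3-methylbut-2-en-1-yl)-3-(triethylsilyloxy)chroman-6-yl]propan-1-ol
Conditions: (S)-2-methyl-CBS-oxazaborolidine [(S)-1-methyl-3,3-diphenyltetrahydro-1H,3H-pyrrolo[1,2-c][1,3,2]oxazaborole] (0.2 equiv), BH3·SMe2 (2 equiv), THF, −20 °C; MeOH quench
Reagents that add atoms: none
Why: Corey–Bakshi–Shibata reduction with the aryl ring as the large group and the methylene as the small group should give the R carbinol, the free phenol only consuming one equivalent of borane.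

**Step 18**
Reactants: 24 the (R)-carbinol of step 17
Product: 25 (3S)-8-(methoxymethoxy)-6-[(2S)-7-(methoxymethoxy)-6-(2-methylbut-3-en-2-yl)chroman-2-yl]-2,2-dimethyl-5-(3-methylbut-2-en-1-yl)-3-(triethylsilyloxy)chromane
Conditions: PPh3, DIAD, THF (0.01 M), 0 °C, slow addition
Reagents that add atoms: none
Why: Intramolecular Mitsunobu etherification in which the phenol displaces the benzylic oxyphosphonium in a 6-exo-tet SN2 closure with inversion, converting the R carbinol into the 2S flavan while the silyl ether blocks the other alcohol.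

**Step 19**
Reactants: 25 the protected flavan of step 18
Product: 26 (3S)-6-[(2S)-7-hydroxy-6-(2-methylbut-3-en-2-yl)chroman-2-yl]-2,2-dimethyl-5-(3-methylbut-2-en-1-yl)chromane-3,8-diol
Conditions: HCl (1.25 M in MeOH), 0 °C → rt
Reagents that add atoms: none
Why: Acid-catalysed methanolysis cleaves both MOM acetals and the TES ether in one operation; the linear prenyl group has no ortho phenol and the monosubstituted vinyl group should not be protonated by cold dilute acid.

**Compound list**

1 | 2-bromo-4,5-dimethoxybenzonitrile | N#Cc1cc(OC)c(OC)cc1Br | starting material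
2 | 2-bromo-4,5-dihydroxybenzonitrile | N#Cc1cc(O)c(O)cc1Br | intermediate
3 | 4-(allyloxy)-2-bromo-5-hydroxybenzonitrile | N#Cc1cc(O)c(OCC=C)cc1Br | intermediate
4 | 4-(allyloxy)-2-bromo-5-(methoxymethoxy)benzonitrile | N#Cc1cc(OCOC)c(OCC=C)cc1Br | intermediate
5 | 3-allyl-2-bromo-5-(methoxymethoxy)-4-oxocyclohexa-1,5-diene-1-carbonitrile (ortho-dienone, not isolated) | N#CC1=C(Br)C(CC=C)C(=O)C(OCOC)=C1 | intermediate
6 | 3-allyl-2-bromo-4-hydroxy-5-(methoxymethoxy)benzonitrile | N#Cc1cc(OCOC)c(O)c(CC=C)c1Br | intermediate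
7 | 2-[2-allyl-3-bromo-4-cyano-6-(methoxymethoxy)phenoxy]-2-methylpropanoyl chloride (not isolated) | N#Cc1cc(OCOC)c(OC(C)(C)C(=O)Cl)c(CC=C)c1Br | intermediate
8 | 2-[2-allyl-3-bromo-4-cyano-6-(methoxymethoxy)phenoxy]-2-methylpropanoic acid | N#Cc1cc(OCOC)c(OC(C)(C)C(=O)O)c(CC=C)c1Br | intermediate
9 | 1,3-dioxoisoindolin-2-yl 2-[2-allyl-3-bromo-4-cyano-6-(methoxymethoxy)phenoxy]-2-methylpropanoate | N#Cc1cc(OCOC)c(OC(C)(C)C(=O)ON2C(=O)c3ccccc3C2=O)c(CC=C)c1Br | intermediate
10 | 1,3-dioxoisoindolin-2-yl 2-[3-bromo-4-cyano-6-(methoxymethoxy)-2-(1,2,4-trioxolan-3-ylmethyl)phenoxy]-2-methylpropanoate (secondary ozonide, not isolated) | N#Cc1cc(OCOC)c(OC(C)(C)C(=O)ON2C(=O)c3ccccc3C2=O)c(CC2OCOO2)c1Br | intermediate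
11 | 1,3-dioxoisoindolin-2-yl 2-[3-bromo-4-cyano-6-(methoxymethoxy)-2-(2-oxoethyl)phenoxy]-2-methylpropanoate | N#Cc1cc(OCOC)c(OC(C)(C)C(=O)ON2C(=O)c3ccccc3C2=O)c(CC=O)c1Br | intermediate
12 | 5-bromo-8-(methoxymethoxy)-2,2-dimethyl-3-oxochromane-6-carbonitrile | N#Cc1cc(OCOC)c2OC(C)(C)C(=O)Cc2c1Br | intermediate
13 | (S)-5-bromo-3-hydroxy-8-(methoxymethoxy)-2,2-dimethylchromane-6-carbonitrile | N#Cc1cc(OCOC)c2OC(C)(C)[C@@H](O)Cc2c1Br | intermediate
14 | (S)-5-bromo-8-(methoxymethoxy)-2,2-dimethyl-3-(triethylsilyloxy)chromane-6-carbonitrile | N#Cc1cc(OCOC)c2OC(C)(C)[C@@H](O[Si](CC)(CC)CC)Cc2c1Br | intermediate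
15 | (S)-8-(methoxymethoxy)-2,2-dimethyl-5-(3-methylbut-2-en-1-yl)-3-(triethylsilyloxy)chromane-6-carbonitrile | N#Cc1cc(OCOC)c2OC(C)(C)[C@@H](O[Si](CC)(CC)CC)Cc2c1CC=C(C)C | intermediate
16 | N-(bromomagnesio) ketimine of 17 (not isolated) | CC(=N[Mg]Br)c1cc(OCOC)c2OC(C)(C)[C@@H](O[Si](CC)(CC)CC)Cc2c1CC=C(C)C | intermediate
17 | 1-[(S)-8-(methoxymethoxy)-2,2-dimethyl-5-(3-methylbut-2-en-1-yl)-3-(triethylsilyloxy)chroman-6-yl]ethan-1-one | CC(=O)c1cc(OCOC)c2OC(C)(C)[C@@H](O[Si](CC)(CC)CC)Cc2c1CC=C(C)C | intermediate
18 | 5-bromo-2,4-dihydroxybenzaldehyde | O=Cc1cc(Br)c(O)cc1O | starting material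
19 | 5-bromo-2-hydroxy-4-(methoxymethoxy)benzaldehyde | O=Cc1cc(Br)c(OCOC)cc1O | intermediate
20 | 2-hydroxy-4-(methoxymethoxy)-5-(2-methylbut-3-en-2-yl)benzaldehyde | O=Cc1cc(C(C)(C)C=C)c(OCOC)cc1O | intermediate
21 | aldol adduct of 17 and 20 (β-hydroxy ketone, both carbinol epimers, not isolated) | O=C(CC(O)c1cc(C(C)(C)C=C)c(OCOC)cc1O)c1cc(OCOC)c2OC(C)(C)[C@@H](O[Si](CC)(CC)CC)Cc2c1CC=C(C)C | intermediate
22 | (E)-enone (chalcone) from 17 and 20 | O=C(/C=C/c1cc(C(C)(C)C=C)c(OCOC)cc1O)c1cc(OCOC)c2OC(C)(C)[C@@H](O[Si](CC)(CC)CC)Cc2c1CC=C(C)C | intermediate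
23 | saturated ketone (dihydrochalcone) | O=C(CCc1cc(C(C)(C)C=C)c(OCOC)cc1O)c1cc(OCOC)c2OC(C)(C)[C@@H](O[Si](CC)(CC)CC)Cc2c1CC=C(C)C | intermediate
24 | (R)-carbinol (1,3-diarylpropan-1-ol) | O[C@H](CCc1cc(C(C)(C)C=C)c(OCOC)cc1O)c1cc(OCOC)c2OC(C)(C)[C@@H](O[Si](CC)(CC)CC)Cc2c1CC=C(C)C | intermediate
25 | (2S)-flavan with (3S)-silyloxy ring D and two MOM ethers | C=CC(C)(C)c1cc2c(cc1OCOC)O[C@H](c1cc(OCOC)c3c(c1CC=C(C)C)C[C@H](O[Si](CC)(CC)CC)C(C)(C)O3)CC2 | intermediate
26 | (3S)-6-[(2S)-7-hydroxy-6-(2-methylbut-3-en-2-yl)chroman-2-yl]-2,2-dimethyl-5-(3-methylbut-2-en-1-yl)chromane-3,8-diol | C=CC(C)(C)c1cc2c(cc1O)O[C@H](c1cc(O)c3c(c1CC=C(C)C)C[C@H](O)C(C)(C)O3)CC2 | target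

**Step count and risks**

Total step count: 19. Longest linear sequence: 17 (steps 1–12 and 15–19).

Steps most likely to fail:

1. Step 8 (new method). Base-mediated enolisation and aldol oligomerisation of the arylacetaldehyde, or intermolecular electron transfer and radical coupling, may outrun the ring closure. The fallback sets out from 11 and closes the same bond with known radical chemistry. Irradiation (blue LED) of 11 with Ru(bpy)3Cl2, Hantzsch ester and iPr2NEt in CH2Cl2 effects reductive decarboxylation of the N-acyloxyphthalimide to the same tertiary α-aryloxy radical. This radical cyclises 6-exo-trig onto the aldehyde carbonyl carbon, and the alkoxy radical is quenched by hydrogen transfer to give racemic 5-bromo-3-hydroxy-8-(methoxymethoxy)-2,2-dimethylchromane-6-carbonitrile F1. Dess–Martin oxidation of F1 comes back to the route at 12.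

2. Step 14. The tertiary σ-allyl palladium may isomerise to the primary one before reductive elimination (loss of γ-selectivity), and oxidative addition into the phenoxide-bearing bromide may be slow. The fallback sets out from 19 and reverses the polarity of the coupling. Borylation of 19 (B2(OH)4, Pd(OAc)2, XPhos, KOAc, EtOH, 80 °C) gives [5-formyl-4-hydroxy-2-(methoxymethoxy)phenyl]boronic acid F2. γ-Selective allyl–aryl coupling of F2 with 3-methylbut-2-en-1-yl acetate (Pd(OAc)2, 1,10-phenanthroline, AgSbF6, 1,2-dichloroethane, 60 °C) then follows. Here the aryl palladium adds across the alkene and β-acetoxy elimination fixes the aryl group on the tertiary carbon, which comes back to the route at 20.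

3. Step 18. The benzylic oxyphosphonium ion, activated by the para oxygen of ring B, may ionise and erode the configuration at flavan C2. The fallback sets out from 23 and closes ring C at the aryl–oxygen bond instead, so that the carbinol C–O bond is never broken. Triflation of the phenol of 23 (PhNTf2, K2CO3, THF) gives the aryl triflate ketone F3. Reduction of F3 with (R)-2-methyl-CBS-oxazaborolidine and BH3·SMe2 gives the (S)-carbinol triflate F4. Intramolecular C–O coupling of F4 (Pd(OAc)2, 2-(di-tert-butylphosphino)-1,1'-binaphthyl, Cs2CO3, toluene, 70 °C) proceeds with retention and comes back to the route at 25.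

**Further compounds**

F1 | step 8 | rac-5-bromo-3-hydroxy-8-(methoxymethoxy)-2,2-dimethylchromane-6-carbonitrile | N#Cc1cc(OCOC)c2OC(C)(C)C(O)Cc2c1Br
F2 | step 14 | [5-formyl-4-hydroxy-2-(methoxymethoxy)phenyl]boronic acid | O=Cc1cc(B(O)O)c(OCOC)cc1O
F3 | step 18 | aryl triflate of ketone 23 | O=C(CCc1cc(C(C)(C)C=C)c(OCOC)cc1OS(=O)(=O)C(F)(F)F)c1cc(OCOC)c2OC(C)(C)[C@@H](O[Si](CC)(CC)CC)Cc2c1CC=C(C)C
F4 | step 18 | (S)-carbinol aryl triflate | O[C@@H](CCc1cc(C(C)(C)C=C)c(OCOC)cc1OS(=O)(=O)C(F)(F)F)c1cc(OCOC)c2OC(C)(C)[C@@H](O[Si](CC)(CC)CC)Cc2c1CC=C(C)C
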